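**Retrosynthetic overview**
- Acid ⇐ Pd-catalysed hydroxycarbonylation of the C7=C8 enol triflate ⇐ kinetic triflation of the trans-decalin C8 ketone.
- Decalin ketone ⇐ one acid-catalysed, enantioselective double ring closure of an acyclic dienyl enol acetate: ring A closes first (C4–C5), ring B second (C9–C10), in the same operation; the enol acetate ends the cascade as the C8 ketone.
- Enol acetate ⇐ copper-catalysed conjugate addition of a dialkylzinc (carrying the C13 stereocentre and the isobutyrate) to a homogeranyl vinyl ketone, zinc enolate trapped with Ac2O.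
- Pieces: (S)-3-bromo-2-methylpropan-1-ol + isobutyryl chloride; geranyl bromide + N-methoxy-N-methylacetamide + vinylmagnesium bromide.

Assumption: both antipodes of the chiral acid catalyst are at hand and the one giving the (4aS,8aS) series is picked in a pilot run; atom labels follow labdane numbering (C4 gem-dimethyl carbon, C5/C10 ring fusion, C8 carboxyl carbon, C9 side-chain carbon, side chain C11–C14 with the methyl on C13).

Step 1
Reactants: 1 (2S)-3-bromo-2-methylpropan-1-ol; 2 2-methylpropanoyl chloride
Product: 3 (2S)-3-bromo-2-methylpropyl 2-methylpropanoate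
Conditions: Et3N, DMAP (cat.), CH2Cl2, 0 °C to rt
Reagents that add atoms: none
Why: Nucleophilic acyl substitution (DMAP-catalysed esterification) at the primary hydroxyl installs the isobutyrate at the start; the stereocentre (the future C13) is not involved.

Step 2
Reactants: 3
Product: 4 (2S)-3-iodo-2-methylpropyl 2-methylpropanoate
Conditions: NaI, acetone, reflux
Reagents that add atoms: sodium iodide, [Na+].[I-]
Why: Finkelstein halide exchange (SN2 at the primary carbon, the neighbouring stereocentre is untouched) gives the iodide needed for iodine–zinc exchange.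

Step 3
Reactants: 5 N-methoxy-N-methylacetamide; 6 geranyl bromide ((2E)-1-bromo-3,7-dimethylocta-2,6-diene)
Product: 8 (4E)-N-methoxy-N,5,9-trimethyldeca-4,8-dienamide, via lithium enolate 7 (not isolated)
Conditions: LiN(iPr)2, THF, −78 °C; then 6, −78 to 0 °C
Reagents that add atoms: none
Why: SN2 alkylation of the Weinreb acetamide enolate by the primary allylic bromide builds the homogeranyl chain; the E alkene is carried over from geranyl bromide.

Step 4
Reactants: 8; 9 vinylmagnesium bromide
Product: 11 (6E)-7,11-dimethyldodeca-1,6,10-trien-3-one, via magnesium hemiaminal 10 (not isolated)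
Conditions: THF, 0 °C; inverse quench into cold 1 M HCl
Reagents that add atoms: none
Why: Weinreb ketone synthesis: the magnesium-chelated tetrahedral intermediate survives until the acidic inverse quench, so one vinyl group is delivered and the freed amine is protonated before it can add to the enone.

Step 5
Reactants: 4; 11
Product: 14 (2R,5Z,9E)-6-acetoxy-2,10,14-trimethylpentadeca-5,9,13-trien-1-yl 2-methylpropanoate, via dialkylzinc 12 (not isolated), via zinc enolate 13 (not isolated)
Conditions: 4, Et2Zn, CuI (cat.), neat, 50 °C, then vacuum; 11, Cu(OTf)2 (3 mol%), P(OEt)3 (6 mol%), toluene, −30 °C; Ac2O, −30 to 0 °C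
Reagents that add atoms: acetic anhydride, CC(=O)OC(C)=O
Why: Iodine–zinc exchange gives an ester-tolerant dialkylzinc whose copper-catalysed 1,4-addition to the vinyl ketone forms the C11–C12 bond and a regiodefined zinc enolate, which Ac2O traps on oxygen as the mainly Z C8=C9 enol acetate; C13 is a bystander and no new stereocentre forms.

Step 6
Reactants: 14
Product: 15 (1R,4aS,8aS)-5,5,8a-trimethyl-1-[(3R)-3-methyl-4-(2-methylpropanoyloxy)butyl]octahydronaphthalen-2(1H)-one
Conditions: chiral imidodiphosphorimidate Brønsted acid (5 mol%), (CF3)3COH, (CF3)2CHOH (3 equiv), −20 °C; aq. NaHCO3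
Reagents that add atoms: none
Why: Proposed new method: the confined chiral acid protonates the terminal trisubstituted alkene in its pocket and the chain closes head-to-tail through a chair–chair transition state (C4 cation attacked by C5 of the E alkene, then the tertiary C10 cation attacked by the enol acetate carbon C9), so the catalyst sets C5/C10 as (4aS,8aS), the E alkene gives the trans ring fusion and the Z enol acetate places the side chain equatorial at C9 (1R, which is also the stable epimer next to the ketone), while the acetoxycarbenium ion passes its acetyl group to the fluorinated alcohol and releases the C8 ketone and the proton; the closest known reactions are imidodiphosphorimidate-catalysed enantioselective cyclizations of homofarnesol-type polyenes and chiral Lewis acid-assisted Brønsted acid cyclizations of polyprenoids, here extended to an enol ester terminator.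

Step 7
Reactants: 15
Product: 17 (1R,4aS,8aS)-5,5,8a-trimethyl-1-[(3R)-3-methyl-4-(2-methylpropanoyloxy)butyl]-1,4,4a,5,6,7,8,8a-octahydronaphthalen-2-yl trifluoromethanesulfonate, via potassium enolate 16 (not isolated)
Conditions: KN(SiMe3)2 (1.05 equiv), THF, −78 °C; then PhNTf2, −78 to 0 °C
Reagents that add atoms: N-phenylbis(trifluoromethanesulfonimide), O=S(=O)(N(c1ccccc1)S(=O)(=O)C(F)(F)F)C(F)(F)F
Why: Kinetic enolate formation at the accessible C7 methylene (more acidic and less hindered than the tertiary C9–H or the isobutyrate α-H) and O-sulfonylation give the C7=C8 enol triflate; no stereocentre is touched.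

Step 8
Reactants: 17
Product: 18 (1R,4aS,8aS)-5,5,8a-trimethyl-1-[(3R)-3-methyl-4-(2-methylpropanoyloxy)butyl]-1,4,4a,5,6,7,8,8a-octahydronaphthalene-2-carboxylic acid (CNP0323283.1)
Conditions: Pd(OAc)2 (5 mol%), 1,3-bis(diphenylphosphino)propane (5 mol%), CO (1 atm), H2O, Et3N, DMF, 60 °C; dilute HCl work-up
Reagents that add atoms: carbon monoxide, [C-]#[O+]; water, O
Why: Palladium-catalysed hydroxycarbonylation (oxidative addition of the alkenyl triflate to zerovalent palladium formed in situ, CO insertion, hydrolysis of the acylpalladium) puts the carboxyl on C8 with the alkene fixed at C7=C8 and leaves the isobutyrate and all stereocentres untouched.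

**Compound list**
1 | (2S)-3-bromo-2-methylpropan-1-ol | OC[C@H](C)CBr | starting material
2 | 2-methylpropanoyl chloride | CC(C)C(Cl)=O | starting material
3 | (2S)-3-bromo-2-methylpropyl 2-methylpropanoate | CC(C)C(=O)OC[C@H](C)CBr | intermediate
4 | (2S)-3-iodo-2-methylpropyl 2-methylpropanoate | CC(C)C(=O)OC[C@H](C)CI | intermediate
5 | N-methoxy-N-methylacetamide | CC(=O)N(C)OC | starting material
6 | geranyl bromide, (2E)-1-bromo-3,7-dimethylocta-2,6-diene | BrC/C=C(\C)CCC=C(C)C | starting material
7 | lithium 1-[methoxy(methyl)amino]ethen-1-olate (not isolated) | C=C(O[Li])N(C)OC | intermediate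
8 | (4E)-N-methoxy-N,5,9-trimethyldeca-4,8-dienamide | CON(C)C(=O)CC/C=C(\C)CCC=C(C)C | intermediate
9 | vinylmagnesium bromide | C=C[Mg]Br | starting material
10 | bromomagnesium (6E)-3-[methoxy(methyl)amino]-7,11-dimethyldodeca-1,6,10-trien-3-olate (not isolated) | C=CC(O[Mg]Br)(N(C)OC)CC/C=C(\C)CCC=C(C)C | intermediate
11 | (6E)-7,11-dimethyldodeca-1,6,10-trien-3-one | C=CC(=O)CC/C=C(\C)CCC=C(C)C | intermediate
12 | bis[(2S)-2-methyl-3-(2-methylpropanoyloxy)propyl]zinc (not isolated) | CC(C)C(=O)OC[C@H](C)C[Zn]C[C@@H](C)COC(=O)C(C)C | intermediate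
13 | [(2S)-2-methyl-3-(2-methylpropanoyloxy)propyl]zinc (2R,5Z,9E)-2,10,14-trimethyl-1-(2-methylpropanoyloxy)pentadeca-5,9,13-trien-6-olate (not isolated) | CC(C)C(=O)OC[C@H](C)C[Zn]O/C(CC/C=C(\C)CCC=C(C)C)=C\CC[C@@H](C)COC(=O)C(C)C | intermediate
14 | (2R,5Z,9E)-6-acetoxy-2,10,14-trimethylpentadeca-5,9,13-trien-1-yl 2-methylpropanoate | CC(C)C(=O)OC[C@H](C)CC/C=C(\OC(C)=O)CC/C=C(\C)CCC=C(C)C | intermediate
15 | (1R,4aS,8aS)-5,5,8a-trimethyl-1-[(3R)-3-methyl-4-(2-methylpropanoyloxy)butyl]octahydronaphthalen-2(1H)-one | CC(C)C(=O)OC[C@H](C)CC[C@H]1C(=O)CC[C@H]2C(C)(C)CCC[C@]12C | intermediate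
16 | potassium (1R,4aS,8aS)-5,5,8a-trimethyl-1-[(3R)-3-methyl-4-(2-methylpropanoyloxy)butyl]-1,4,4a,5,6,7,8,8a-octahydronaphthalen-2-olate (not isolated) | CC(C)C(=O)OC[C@H](C)CC[C@H]1C(O[K])=CC[C@H]2C(C)(C)CCC[C@]12C | intermediate
17 | (1R,4aS,8aS)-5,5,8a-trimethyl-1-[(3R)-3-methyl-4-(2-methylpropanoyloxy)butyl]-1,4,4a,5,6,7,8,8a-octahydronaphthalen-2-yl trifluoromethanesulfonate | CC(C)C(=O)OC[C@H](C)CC[C@H]1C(OS(=O)(=O)C(F)(F)F)=CC[C@H]2C(C)(C)CCC[C@]12C | intermediate
18 | (1R,4aS,8aS)-5,5,8a-trimethyl-1-[(3R)-3-methyl-4-(2-methylpropanoyloxy)butyl]-1,4,4a,5,6,7,8,8a-octahydronaphthalene-2-carboxylic acid | CC(C)C(=O)OC[C@H](C)CC[C@H]1C(C(=O)O)=CC[C@H]2C(C)(C)CCC[C@]12C | target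

**Step count and weak points**

Total steps: 8. Longest linear sequence: 6 (steps 3, 4, 5, 6, 7, 8 from geranyl bromide; equally 1, 2, 5, 6, 7, 8 from the bromo alcohol).

Most likely to fail, first: step 6. Catalyst-controlled double ring closure onto an enol ester has no direct precedent; the acid may protonate the enol acetate or stop after ring A, and the enantiomeric excess is unknown. The fallback sets out from 14 and comes back at 15 and gives up the single cascade for a stepwise closure. The stoichiometric SnCl4 complex of (R)-2'-methoxy-1,1'-binaphthalen-2-ol (toluene, −78 °C, antipode chosen as for the catalyst) protonates only the terminal alkene and closes ring A. This gives the monocycles (2R,5Z)-6-acetoxy-8-[(1S)-2,2-dimethyl-6-methylidenecyclohexyl]-2-methyloct-5-en-1-yl 2-methylpropanoate F1 and (2R,5Z)-6-acetoxy-2-methyl-8-[(1S)-2,6,6-trimethylcyclohex-2-en-1-yl]oct-5-en-1-yl 2-methylpropanoate F2, which are isolated so that the enantiomeric purity at C5 can be checked. CF3CO2H/SnCl4 (CH2Cl2, −78 °C) then re-ionises C10 in both and closes ring B onto the enol acetate under control of the C5 centre, giving 15.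

Second: step 5. The vinyl ketone can oligomerise, only one alkyl group of the dialkylzinc is transferred, and O- versus C-acetylation of the zinc enolate is not guaranteed. The fallback sets out from 3 and 11 and comes back at 14, with no organozinc and no need for step 2. Nickel-catalysed reductive conjugate addition of bromide 3 to enone 11 (NiCl2(dme), neocuproine, Mn, Et3SiCl, DMF, rt) gives the silyl enol ether (2R,5Z,9E)-2,10,14-trimethyl-6-(triethylsilyloxy)pentadeca-5,9,13-trien-1-yl 2-methylpropanoate F3. Fluoride-triggered acyl exchange (Bu4N[Ph3SiF2], Ac2O, THF, −78 to 0 °C) then gives 14.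

Third: step 7. A strong base next to the isobutyrate, and the choice between C7 and C9 enolisation, are the concerns. The fallback sets out from 15 and comes back at 17 and separates enolisation from triflation. LiN(SiMe3)2 is added to 15 and Me3SiCl (internal quench, THF, −78 °C) to give (2R)-2-methyl-4-[(1R,4aS,8aS)-5,5,8a-trimethyl-2-(trimethylsilyloxy)-1,4,4a,5,6,7,8,8a-octahydronaphthalen-1-yl]butyl 2-methylpropanoate F4, which is purified from any C8=C9 isomer. CsF/PhNTf2 (1,2-dimethoxyethane, rt) then converts F4 into 17 without free amide base.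

**Further compounds**
F1 | step 6 | (2R,5Z)-6-acetoxy-8-[(1S)-2,2-dimethyl-6-methylidenecyclohexyl]-2-methyloct-5-en-1-yl 2-methylpropanoate | CC(C)C(=O)OC[C@H](C)CC/C=C(\OC(C)=O)CC[C@@H]1C(=C)CCCC1(C)C
F2 | step 6 | (2R,5Z)-6-acetoxy-2-methyl-8-[(1S)-2,6,6-trimethylcyclohex-2-en-1-yl]oct-5-en-1-yl 2-methylpropanoate | CC(C)C(=O)OC[C@H](C)CC/C=C(\OC(C)=O)CC[C@@H]1C(C)=CCCC1(C)C
F3 | step 5 | (2R,5Z,9E)-2,10,14-trimethyl-6-(triethylsilyloxy)pentadeca-5,9,13-trien-1-yl 2-methylpropanoate | CC(C)C(=O)OC[C@H](C)CC/C=C(\O[Si](CC)(CC)CC)CC/C=C(\C)CCC=C(C)C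
F4 | step 7 | (2R)-2-methyl-4-[(1R,4aS,8aS)-5,5,8a-trimethyl-2-(trimethylsilyloxy)-1,4,4a,5,6,7,8,8a-octahydronaphthalen-1-yl]butyl 2-methylpropanoate | CC(C)C(=O)OC[C@H](C)CC[C@H]1C(O[Si](C)(C)C)=CC[C@H]2C(C)(C)CCC[C@]12C
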